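Readings and results come from a simulation with made-up constants; the scatter is artificial.

Set side by side, the north and south-east runs differ in charge, 0.56 M against 0.88 M, yet as fractions of the charge they keep G against X at nearly the same ratio: summed over the five readings, 0.474 in the north run and 0.481 in the south-east run.

| flask | X | remark | time |
|---|---|---|---|
| north | 0.56 M | run made earlier |  |
| south-east | 0.88 M | run made earlier |  |
| flask | 0.40 M |  | 2.5 min |

| run | time / min | G / % | L / % | X / % |
|---|---|---|---|---|
| north | 0.250 | 21.8 | 15.7 | 45.2 |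
| north | 0.833 | 11.7 | 40.5 | 21.9 |
| north | 1.33 | 3.9 | 51.8 | 13.7 |
| north | 2.00 | 4.1 | 59.2 | 5.3 |
| north | 3.00 | 0.9 | 64.1 | 3.4 |
| south-east | 0.250 | 21.8 | 16.2 | 41.6 |
| south-east | 0.833 | 8.7 | 37.8 | 18.7 |
| south-east | 1.33 | 4.4 | 48.3 | 9.2 |
| south-east | 2.00 | 1.2 | 53.7 | 6.0 |
| south-east | 3.00 | 1.9 | 56.7 | 3.5 |

(readings scatter by 1 percentage point)

* share of G in G plus L at 0.080 s
* share of G in G plus L at 2.5 min
* which of G and L there is more of at 2.5 min

Our bench rule is that G rides on X, as in a pre-equilibrium, and we carry the standing ratio, G over X summed across both runs, 0.477, a reading with the scatter of its runs. For the flask, charged at 0.40 M, we take X at 2.5 min from the north run, midway between its last two readings in time, as 4.24%, so by our estimate G is 2.03%. L, averaged over those readings and run straight down the charge, is 64.9%, which gives G a share of 3.03%. But this flask is charged with X and no G, so its ratio has to climb, and 0.080 s is 0.00533 of the time of the first reading, which lies beyond the rule's border; there we count steps instead, G lying one step from X and L behind J, so we expect G's share in this flask to stand near complete.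

The forecast says 99.6% early, 2.4% late, with L ahead, and holds that “G then drains with X”; its late share is lower than ours.

The flask gives 99.8% and 3.47%, with L ahead at 66.6% against 2.40% of G.

    X + G → Z (k = 0.0470 M⁻¹ s⁻¹)
    X ⇌ G (K = 0.510, k = 0.150 s⁻¹)
    J → L (k = 0.250 s⁻¹)
    G → E (k = 3.20 × 10⁻⁴ s⁻¹)
    J ⇌ D (K = 1.70, k = 0.0310 s⁻¹)
    X ⇌ J (K = 0.340, k = 0.0310 s⁻¹)
    D → Q (k = 0.0920 s⁻¹)

At 2.5 min the flask holds G over X at 0.536, and our ratio on its X and L gives 3.10%. Charged at 1.0 M, the neighbouring flask also holds 0.536, and the ratio on its X and L gives 2.57% against its actual 2.88%, with L at 54.6%.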